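## Structural features

- The target is a 3-O-methyl dihydroflavonol: a 2,3-dihydro-4H-chromen-4-one whose pyranone ring C is fused to benzene ring A along C4a–C8a and carries the 3-hydroxy-4-methoxyphenyl ring B at C2.
- C2 (benzylic, bonded to O1) and C3 (bonded to the methoxy group and to the C4 ketone) are adjacent stereocentres, both R, with aryl and methoxy trans.
- Ring A has three contiguous oxygens: free hydroxyls at C5 and C6, a methyl ether at C7, and C8 unsubstituted. The C5 hydroxyl is hydrogen-bonded to the C4 carbonyl; ring B has one free phenol at C3′.
- The molecule is fragile at C3–H, which is α to the ketone and β to O1. Base can epimerise C3 or expel the O1 phenoxide to give a chalcone, which destroys both centres.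
- The C2–O1 bond is a 4-methoxybenzylic ether that acid can ionise, and the 5,6-dihydroxy unit is easily oxidised.
- The real difficulty is the distribution of methyl groups, not the ring system. One aliphatic methyl ether at C3 and two aryl methyl ethers must end up beside three free phenols, so a 3-hydroxyl cannot be methylated late, and the two centres must be set in an epimerisable α-alkoxy ketone.
- The key step uses the fact that C3 is bonded to exactly three different partners: the C4 carbonyl carbon, the methoxy oxygen and C2. A ketocarbene centred on C3 already holds C4 and can take up the oxygen of methanol and the carbonyl carbon of the ring B aldehyde in one operation.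
- The C5 oxygen, peri to C4=O, is the one ring A position that a Lewis acid can address selectively through a chelate; this is used in the last step.

## Logic of the disconnections

**12 ⇒ 11.** No skeletal bond is cut; the O6–CH2Ph, O3′–CH2Ph and O5–CH3 bonds are restored. The oxidisable 5,6-dihydroxy unit and the ring B phenol are thereby carried in masked form until the end, and 11 has no acidic O–H. The forward step needs one Lewis acid that removes two benzyl groups and the chelated methyl group but leaves the methyl ethers at O3, O7 and O4′ and the C2–O1 bond alone.

**11 ⇒ 10.** The O1–C2 bond of ring C is cut. C2 is a benzylic carbon that can carry a hydroxyl, and O1 is a phenol ortho to the ketone. Ring C becomes an open β-hydroxy α-methoxy ketone whose two centres can be made intermolecularly. The closure must invert C2 cleanly, so the open-chain compound has to be the syn (2R,3S) diastereomer, and it must not trigger β-elimination.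

**10 ⇒ 9.** The O8a–Si bond is restored. A free phenol ortho to a carbene precursor would insert intramolecularly and give a benzofuranone, so it is masked by a bulky silyl group. The demand is a desilylation that is not basic enough to enolise C3 or to reverse the aldol.

**9 ⇒ 6 + 7 + 8.** The C2–C3 bond and the C3–OMe bond are cut together. C3 becomes a carbene carbon next to the ketone, 8 supplies the methoxy oxygen as a nucleophile and 7 supplies C2 as an electrophile. Three fragments result, two of them purchased, and both stereocentres and the aliphatic methyl ether appear in one step with no hydroxyl left to methylate. The forward step must trap the ylide faster than the proton shift, control both new centres by the catalyst, and keep the ortho substituents of 6 from capturing the carbene. For that reason the oxygen next to the acyl group carries methyl and not benzyl (a benzyl group would migrate in an oxonium ylide), and the other carries the bulky silyl group.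

**6 ⇒ 4 (through 5).** The C3=N2 bond is cut back to a methyl ketone. The ketone has a single enolisable position, so activation as the trifluoroacetyl derivative 5 and diazo transfer are unambiguous. The silyl ether must survive a lithium amide at low temperature.

**4 ⇒ 3 ⇒ 2.** The O8a–Si and O6–CH2Ph bonds are cut. The two phenols of 2 differ because one is chelated to the acetyl group. The demand is a monobenzylation that touches only the free one.

**2 ⇒ 1.** The C4–C4a bond is cut. 1 has two equivalent free ring positions, so C-acetylation can give only one product and fixes the whole oxygen pattern of ring A. The acylation must not cleave a methyl ether.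

## Other disconnections considered

**Alternative 1:** Ring C is cut at C2–C3 and O1–C8a and ring A is removed altogether, so that C4a and C8a are the two CH carbons of a dihydropyranone.

- Forward key step: hetero-Diels–Alder reaction of 7 with the diene A1 under a chiral (salen)CrCl Lewis acid (trivalent chromium), then loss of methanol to give A2.
- In favour: the cycloaddition of aromatic aldehydes with 1-alkoxy-3-silyloxy dienes under this catalysis is an established enantioselective reaction. It forms C2–C3 and closes ring C at once, and the C3 methoxy group arrives inside a building block.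
- Against: a concerted endo pathway normally places the C2 and C3 substituents cis, so trans-A2 would depend on a stepwise pathway or on epimerising C3. More seriously, ring A with three differentiated contiguous oxygens would then have to be built on the C4a=C8a enone. Annulation, aromatisation and differentiation of the oxygens each add steps and regiochemical questions next to the base-sensitive C3.
- Comparison: on mechanism the alternative is the better of the two, since the bond-forming reaction has closer precedent and closes a ring. On the origin of the C3 ether it is equal. On structure and step economy it is clearly weaker, because the chosen plan buys ring A complete in 1 and reaches the target in eight steps, whereas building ring A last would take roughly twice as many.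

**Alternative 2:** Ring C is cut at O1–C8a and C4–C4a, so that ring A is inserted as an aryne between the hydroxyl oxygen and the ester carbon of the anti hydroxy ester A4.

- Forward key step: CsF releases the aryne from the silyl aryl triflate A3, the potassium alkoxide of A4 adds at C8a and the aryl anion at C4a acylates on the ester to give A5, which is the same compound as 11.
- In favour: the regiochemistry is the natural one, because the nucleophile adds to the aryne carbon remote from the flanking methoxy group and the anion develops next to it. C2 is retained, so no Mitsunobu step is needed, and the product enters the same last step.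
- Against: a potassium β-alkoxide of an α-methoxy ester can undergo retro-aldol cleavage and α-epimerisation, either of which erases the stereochemistry that A4 brings. Proton capture by the aryl anion would stop at the simple aryl ether. A3 needs several steps from a trioxygenated phenol, and A4 needs its own anti-selective asymmetric glycolate aldol.
- Comparison: in convergence and in the steps after the coupling the alternative is better, saving the desilylation and the ring closure. The overall count is not lower, because both partners need multistep preparation. It exposes preformed stereocentres to a strong base, whereas the chosen plan creates them under nearly neutral conditions. Its own precedent for closing a chromanone in this way is modest, so it is not better founded.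

**Alternative 3:** Ring C is cut at C3–C4.

- Forward key step: a chiral triazolium-derived carbene converts the ring A formyl group of the racemic dialdehyde A6 into an acyl anion equivalent that adds to the aliphatic aldehyde carbon. The α-aryl α-aryloxy centre at C2 enolises quickly enough for a dynamic resolution, giving A7.
- In favour: the reaction is metal-free, closes ring C, sets both centres from a racemic substrate with one catalyst, and needs no diazo compound.
- Against: A7 has a free 3-hydroxyl that must then be methylated next to an enolisable ketone, the operation that the carbene route avoids. The catalyst would have to choose the hindered, electron-rich, doubly ortho-substituted aryl aldehyde over the aliphatic one as acyl anion donor, against the usual preference. The acyloin product can isomerise, and A6 with its labile aldehyde needs a preparation of its own.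
- Comparison: it is equal in the number of centres set in the key step and better in that the key step closes the ring and uses safer reagents. It is weaker in the functional-group outcome (an extra methylation), in chemoselectivity, and slightly in step count.

Key step: step 5

Remarks on the chemistry:
- The syn adduct 9 with the (2R,3S) configuration is the one that the inverting closure of step 7 converts into the (2R,3R) series; the descriptors of 9, 10, 11 and 12 are consistent with this.
- 1 and 7 are taken as catalogue compounds (1 is otherwise one dithionite reduction from 2,6-dimethoxy-1,4-benzoquinone, 7 one benzylation from isovanillin).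
- The sense of induction of the phosphoric acid is not derived: the enantiomer to be used is the one that leads to 9.

## Route

Step 1
Reactants: 1 2,6-dimethoxybenzene-1,4-diol
Product: 2 1-(3,6-dihydroxy-2,4-dimethoxyphenyl)ethan-1-one
Conditions: AcOH, BF3·OEt2, 90 °C, Ar; then H2O
Reagents that add atoms: acetic acid, CC(=O)O
Why: Friedel–Crafts C-acylation (through the aryl acetate and a Fries shift) at one of the two equivalent free positions, ortho to the unhindered hydroxyl; the difluoroboron chelate of the product should stop a second acylation, and BF3 is not expected to cleave the methyl ethers as AlCl3 would.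

Step 2
Reactants: 2 1-(3,6-dihydroxy-2,4-dimethoxyphenyl)ethan-1-one
Product: 3 1-[3-(benzyloxy)-6-hydroxy-2,4-dimethoxyphenyl]ethan-1-one
Conditions: BnBr (1.05 equiv), K2CO3, acetone, rt, Ar
Reagents that add atoms: benzyl bromide, BrCc1ccccc1
Why: Williamson etherification; the C6 hydroxyl is tied up in a hydrogen bond to the acetyl group, so one equivalent of halide with a weak base should alkylate only the free C3 hydroxyl, and exclusion of air protects the hydroquinone.

Step 3
Reactants: 3 1-[3-(benzyloxy)-6-hydroxy-2,4-dimethoxyphenyl]ethan-1-one
Product: 4 1-[3-(benzyloxy)-2,4-dimethoxy-6-{[tri(propan-2-yl)silyl]oxy}phenyl]ethan-1-one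
Conditions: iPr3SiOTf, 2,6-lutidine, CH2Cl2, 0 °C to rt
Reagents that add atoms: tri(propan-2-yl)silyl trifluoromethanesulfonate, CC(C)[Si](OS(=O)(=O)C(F)(F)F)(C(C)C)C(C)C
Why: O-silylation of the chelated phenol, for which the silyl triflate is reactive enough; the bulky group should survive the base of step 4 and the weak acid of step 5 and shields its oxygen from the carbene.

Step 4
Reactants: 4 1-[3-(benzyloxy)-2,4-dimethoxy-6-{[tri(propan-2-yl)silyl]oxy}phenyl]ethan-1-one
Product: 6 1-[3-(benzyloxy)-2,4-dimethoxy-6-{[tri(propan-2-yl)silyl]oxy}phenyl]-2-diazoethan-1-one, via trifluoroacetyl ketone 5 (not isolated)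
Conditions: a) LiN(SiMe3)2, THF, −78 °C; CF3CO2CH2CF3; dilute HCl quench, crude 5 taken on; b) 4-acetamidobenzenesulfonyl azide, Et3N, H2O (1 equiv), MeCN, rt
Reagents that add atoms: 4-acetamidobenzenesulfonyl azide, CC(=O)Nc1ccc(cc1)S(=O)(=O)N=[N+]=[N-]; 2,2,2-trifluoroethyl trifluoroacetate, O=C(OCC(F)(F)F)C(F)(F)F (its CF3CO group enters 5 only and is lost again)
Why: Detrifluoroacetylative diazo transfer: Claisen-type trifluoroacetylation of the only enolisable position activates the methyl ketone, and diazo transfer to the diketone is followed by loss of the trifluoroacetyl group onto the sulfonamide nitrogen; the acetamido-substituted azide is chosen as the less hazardous transfer reagent.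

Step 5
Reactants: 6 1-[3-(benzyloxy)-2,4-dimethoxy-6-{[tri(propan-2-yl)silyl]oxy}phenyl]-2-diazoethan-1-one; 7 3-(benzyloxy)-4-methoxybenzaldehyde (1.5 equiv); 8 methanol (1.2 equiv)
Product: 9 (2R,3S)-1-[3-(benzyloxy)-2,4-dimethoxy-6-{[tri(propan-2-yl)silyl]oxy}phenyl]-3-[3-(benzyloxy)-4-methoxyphenyl]-3-hydroxy-2-methoxypropan-1-one
Conditions: Rh2(OAc)4 (2 mol%), 3,3′-bis(2,4,6-triisopropylphenyl)-1,1′-binaphthyl-2,2′-diyl hydrogen phosphate (10 mol%; acid enantiomer chosen for 2R,3S), 4 Å MS, CH2Cl2, 0 °C; 6 and 8 added together over 3 h
Reagents that add atoms: none
Why: Proposed new method: Rh2(OAc)4 expels N2 from 6 to give an electrophilic ketocarbene at C3, the oxygen of 8 adds to it, and the oxonium ylide, which behaves as a rhodium-associated enol of the α-methoxy ketone, is captured at carbon by aldehyde 7 before the 1,2-proton shift can finish a plain O–H insertion, forming C3–OMe and C2–C3. No ring is closed in this step, so no mode of closure applies. The closest known reaction types are the aldol-type three-component coupling of aryldiazoacetates with alcohols and aldehydes and the Mannich-type coupling of diazoketones with alcohols and imines under Rh2(OAc)4 and a chiral phosphoric acid; pairing a terminal diazoketone with an aldehyde is the extension. Both new centres, the methoxy-bearing carbon (R) and the carbinol carbon (S), arise in the same C–C bond formation, and their absolute and relative (syn) configuration is to be set by the bifunctional acid, whose P=O accepts the enol O–H while its P–OH binds the aldehyde oxygen inside the pocket of the 3,3′-aryl groups. The step needs chemoselectivity for trapping over proton transfer, which is served by keeping 8 low and 7 in excess, by slow addition, by low temperature and by molecular sieves to exclude water. It also needs freedom from intramolecular capture of the carbene, which the substrate secures: the two ortho oxygens carry a methyl group that does not migrate and a bulky silyl group, and no O–H is present in 6.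

Step 6
Reactants: 9 (2R,3S)-1-[3-(benzyloxy)-2,4-dimethoxy-6-{[tri(propan-2-yl)silyl]oxy}phenyl]-3-[3-(benzyloxy)-4-methoxyphenyl]-3-hydroxy-2-methoxypropan-1-one
Product: 10 (2R,3S)-1-[3-(benzyloxy)-6-hydroxy-2,4-dimethoxyphenyl]-3-[3-(benzyloxy)-4-methoxyphenyl]-3-hydroxy-2-methoxypropan-1-one
Conditions: Bu4NF, AcOH (1:1), THF, 0 °C
Reagents that add atoms: none
Why: Fluoride-induced cleavage of the aryl silyl ether; buffering with acetic acid keeps the medium from becoming basic, so that neither retro-aldol cleavage nor enolisation at the methoxy-bearing carbon should occur, and both stereocentres are carried through unchanged.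

Step 7
Reactants: 10 (2R,3S)-1-[3-(benzyloxy)-6-hydroxy-2,4-dimethoxyphenyl]-3-[3-(benzyloxy)-4-methoxyphenyl]-3-hydroxy-2-methoxypropan-1-one
Product: 11 (2R,3R)-6-(benzyloxy)-2-[3-(benzyloxy)-4-methoxyphenyl]-3,5,7-trimethoxy-2,3-dihydro-4H-chromen-4-one
Conditions: PPh3, DIAD (added slowly), THF, 0 °C
Reagents that add atoms: none
Why: Intramolecular Mitsunobu etherification (6-exo-tet): the ketone-activated phenol is acidic enough to protonate the betaine and displaces the oxyphosphonium group at the benzylic carbon with inversion, which turns the S carbinol into R at C2 and places the aryl group trans to the untouched C3 methoxy group.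

Step 8
Reactants: 11 (2R,3R)-6-(benzyloxy)-2-[3-(benzyloxy)-4-methoxyphenyl]-3,5,7-trimethoxy-2,3-dihydro-4H-chromen-4-one
Product: 12 (2R,3R)-5,6-dihydroxy-2-(3-hydroxy-4-methoxyphenyl)-3,7-dimethoxy-2,3-dihydro-4H-chromen-4-one
Conditions: BCl3 (6 equiv), C6HMe5 (6 equiv), CH2Cl2, −78 to 0 °C; then MeOH, H2O
Reagents that add atoms: none
Why: Lewis-acid ether cleavage: BCl3 removes both benzyl groups at low temperature while pentamethylbenzene takes up the benzyl cations and protects the free C8 position, and on warming the boron chelate between the C4 carbonyl and O5 delivers chloride to the 5-O-methyl group only; the methyl ethers at O3, O7 and O4′ have no such six-membered chelate and should persist, and no base touches C3.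

## Compound list

1 | 2,6-dimethoxybenzene-1,4-diol | COc1cc(O)cc(OC)c1O | starting material
2 | 1-(3,6-dihydroxy-2,4-dimethoxyphenyl)ethan-1-one | CC(=O)c1c(O)cc(OC)c(O)c1OC | intermediate
3 | 1-[3-(benzyloxy)-6-hydroxy-2,4-dimethoxyphenyl]ethan-1-one | CC(=O)c1c(O)cc(OC)c(OCc2ccccc2)c1OC | intermediate
4 | 1-[3-(benzyloxy)-2,4-dimethoxy-6-{[tri(propan-2-yl)silyl]oxy}phenyl]ethan-1-one | CC(=O)c1c(O[Si](C(C)C)(C(C)C)C(C)C)cc(OC)c(OCc2ccccc2)c1OC | intermediate
5 | 1-[3-(benzyloxy)-2,4-dimethoxy-6-{[tri(propan-2-yl)silyl]oxy}phenyl]-4,4,4-trifluorobutane-1,3-dione | O=C(CC(=O)C(F)(F)F)c1c(O[Si](C(C)C)(C(C)C)C(C)C)cc(OC)c(OCc2ccccc2)c1OC | intermediate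
6 | 1-[3-(benzyloxy)-2,4-dimethoxy-6-{[tri(propan-2-yl)silyl]oxy}phenyl]-2-diazoethan-1-one | [N-]=[N+]=CC(=O)c1c(O[Si](C(C)C)(C(C)C)C(C)C)cc(OC)c(OCc2ccccc2)c1OC | intermediate
7 | 3-(benzyloxy)-4-methoxybenzaldehyde | COc1ccc(C=O)cc1OCc1ccccc1 | starting material
8 | methanol | CO | starting material
9 | (2R,3S)-1-[3-(benzyloxy)-2,4-dimethoxy-6-{[tri(propan-2-yl)silyl]oxy}phenyl]-3-[3-(benzyloxy)-4-methoxyphenyl]-3-hydroxy-2-methoxypropan-1-one | COc1ccc([C@H](O)[C@@H](OC)C(=O)c2c(O[Si](C(C)C)(C(C)C)C(C)C)cc(OC)c(OCc3ccccc3)c2OC)cc1OCc1ccccc1 | intermediate
10 | (2R,3S)-1-[3-(benzyloxy)-6-hydroxy-2,4-dimethoxyphenyl]-3-[3-(benzyloxy)-4-methoxyphenyl]-3-hydroxy-2-methoxypropan-1-one | COc1ccc([C@H](O)[C@@H](OC)C(=O)c2c(O)cc(OC)c(OCc3ccccc3)c2OC)cc1OCc1ccccc1 | intermediate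
11 | (2R,3R)-6-(benzyloxy)-2-[3-(benzyloxy)-4-methoxyphenyl]-3,5,7-trimethoxy-2,3-dihydro-4H-chromen-4-one | COc1ccc([C@H]2Oc3cc(OC)c(OCc4ccccc4)c(OC)c3C(=O)[C@@H]2OC)cc1OCc1ccccc1 | intermediate
12 | (2R,3R)-5,6-dihydroxy-2-(3-hydroxy-4-methoxyphenyl)-3,7-dimethoxy-2,3-dihydro-4H-chromen-4-one | COc1ccc([C@H]2Oc3cc(OC)c(O)c(O)c3C(=O)[C@@H]2OC)cc1O | target

## Step count and least certain steps

Total step count: 8. Longest linear sequence: 8 steps (1 to 12); 7 and 8 enter at step 5.

**Step 5 (key step, carries the label).**
- What may go wrong: proton transfer within the oxonium ylide, or its protonation by the acid, may finish the O–H insertion before the electron-rich and weakly electrophilic aldehyde is engaged. The ortho methoxy oxygen may close onto the carbene and lead to a benzofuranone. Control of the relative or absolute configuration may be insufficient.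
- Fallback by known chemistry, setting out from 3 and returning at 11: methoxymethylation (MeOCH2Cl, iPr2NEt, CH2Cl2) would give the methoxymethyl-protected acetophenone F1. Claisen–Schmidt condensation with 7 (KOH, EtOH) would give the (E)-chalcone F2. Juliá–Colonna epoxidation (poly-L-leucine, urea–H2O2, DBU, THF; poly-D-leucine if the other face is attacked) would give the (2R,3S)-epoxy ketone F3. HCl in MeOH would remove the acetal and let the freed phenol open the epoxide at the benzylic carbon with inversion, giving the trans-3-hydroxyflavanone F4, which is the same compound as A7. MeI and Ag2O would then methylate the only hydroxyl to give 11, and step 8 follows. This gives up the entry of the methoxy group as methanol, but at that stage no phenol is free, so the methylation is unambiguous.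

**Step 7.**
- What may go wrong: the activated benzylic centre, stabilised by the 4-methoxyphenyl group, may ionise, which erodes the inversion and gives the 2,3-cis isomer. The betaine may also induce β-elimination to the hydroxychalcone, which would reclose without stereocontrol.
- Fallback, setting out from 9 and returning at 11 without passing through 10: MsCl and Et3N in CH2Cl2 at −30 °C would convert the carbinol into the benzylic methanesulfonate F5 while the phenol is still silylated. CsF in MeCN at 0 °C would then unmask the phenoxide, which displaces the sulfonate intramolecularly with inversion. The leaving group is thus installed before any phenoxide exists, and the desilylation and closure are merged into one operation.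

**Step 8.**
- What may go wrong: demethylation may continue at O7, O4′ or O3 once boron is bound to the neighbouring oxygens, or the Lewis acid may ionise the C2–O1 bond with epimerisation at C2.
- Fallback, setting out from 11 and returning at 12: hydrogenolysis (H2, 10% Pd/C, EtOAc) would remove both benzyl groups under neutral conditions and give the debenzylated 5-O-methyl flavanonol F6. MgI2 in Et2O–toluene would then cleave only the methyl ether chelated to the C4 carbonyl. The two deprotections are thereby separated, and no benzyl cation is formed next to the electron-rich ring A.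

**Step 4.**
- What may go wrong: in the lithium enolate the silyl group may move from the phenolic oxygen to the enolate oxygen, and C-trifluoroacetylation of the doubly ortho-substituted ketone may be slow.
- Fallback, setting out from 4 and returning at 6: soft enolisation (Me3SiOTf, Et3N, CH2Cl2, 0 °C) would give the trimethylsilyl enol ether F7 without a lithium enolate. N-Bromosuccinimide in THF at −78 °C would give the bromomethyl ketone F8. N,N′-Ditosylhydrazine and DBU in THF at 0 °C would convert it into 6 by substitution and loss of two sulfinate groups. The diazo group is then built on an α-bromoketone instead of by transfer to an activated enolate.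

## Further compounds

F1 | step 5 | 1-[3-(benzyloxy)-2,4-dimethoxy-6-(methoxymethoxy)phenyl]ethan-1-one | CC(=O)c1c(OCOC)cc(OC)c(OCc2ccccc2)c1OC
F2 | step 5 | (2E)-1-[3-(benzyloxy)-2,4-dimethoxy-6-(methoxymethoxy)phenyl]-3-[3-(benzyloxy)-4-methoxyphenyl]prop-2-en-1-one | COCOc1cc(OC)c(OCc2ccccc2)c(OC)c1C(=O)/C=C/c1ccc(OC)c(OCc2ccccc2)c1
F3 | step 5 | [(2R,3S)-3-[3-(benzyloxy)-4-methoxyphenyl]oxiran-2-yl][3-(benzyloxy)-2,4-dimethoxy-6-(methoxymethoxy)phenyl]methanone | COc1ccc([C@@H]2O[C@H]2C(=O)c2c(OCOC)cc(OC)c(OCc3ccccc3)c2OC)cc1OCc1ccccc1
F4 | step 5 | (2R,3R)-6-(benzyloxy)-2-[3-(benzyloxy)-4-methoxyphenyl]-3-hydroxy-5,7-dimethoxy-2,3-dihydro-4H-chromen-4-one | COc1ccc([C@H]2Oc3cc(OC)c(OCc4ccccc4)c(OC)c3C(=O)[C@@H]2O)cc1OCc1ccccc1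
F5 | step 7 | (1S,2R)-3-[3-(benzyloxy)-2,4-dimethoxy-6-{[tri(propan-2-yl)silyl]oxy}phenyl]-1-[3-(benzyloxy)-4-methoxyphenyl]-2-methoxy-3-oxopropyl methanesulfonate | COc1ccc([C@H](OS(C)(=O)=O)[C@@H](OC)C(=O)c2c(O[Si](C(C)C)(C(C)C)C(C)C)cc(OC)c(OCc3ccccc3)c2OC)cc1OCc1ccccc1
F6 | step 8 | (2R,3R)-6-hydroxy-2-(3-hydroxy-4-methoxyphenyl)-3,5,7-trimethoxy-2,3-dihydro-4H-chromen-4-one | COc1ccc([C@H]2Oc3cc(OC)c(O)c(OC)c3C(=O)[C@@H]2OC)cc1O
F7 | step 4 | {[1-(3-(benzyloxy)-2,4-dimethoxy-6-{[tri(propan-2-yl)silyl]oxy}phenyl)ethenyl]oxy}(trimethyl)silane | C=C(O[Si](C)(C)C)c1c(O[Si](C(C)C)(C(C)C)C(C)C)cc(OC)c(OCc2ccccc2)c1OC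
F8 | step 4 | 1-[3-(benzyloxy)-2,4-dimethoxy-6-{[tri(propan-2-yl)silyl]oxy}phenyl]-2-bromoethan-1-one | BrCC(=O)c1c(O[Si](C(C)C)(C(C)C)C(C)C)cc(OC)c(OCc2ccccc2)c1OC
A1 | alternative 1 | (1Z,3E)-1,4-dimethoxy-2-[(trimethylsilyl)oxy]buta-1,3-diene | CO/C=C/C(O[Si](C)(C)C)=C/OC
A2 | alternative 1 | (2R,3R)-2-[3-(benzyloxy)-4-methoxyphenyl]-3-methoxy-2,3-dihydro-4H-pyran-4-one | COc1ccc([C@H]2OC=CC(=O)[C@@H]2OC)cc1OCc1ccccc1
A3 | alternative 2 | 4-(benzyloxy)-3,5-dimethoxy-2-(trimethylsilyl)phenyl trifluoromethanesulfonate | COc1cc(OS(=O)(=O)C(F)(F)F)c([Si](C)(C)C)c(OC)c1OCc1ccccc1
A4 | alternative 2 | methyl (2R,3R)-3-[3-(benzyloxy)-4-methoxyphenyl]-3-hydroxy-2-methoxypropanoate | COc1ccc([C@@H](O)[C@@H](OC)C(=O)OC)cc1OCc1ccccc1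
A5 | alternative 2 | (2R,3R)-6-(benzyloxy)-2-[3-(benzyloxy)-4-methoxyphenyl]-3,5,7-trimethoxy-2,3-dihydro-4H-chromen-4-one | COc1ccc([C@H]2Oc3cc(OC)c(OCc4ccccc4)c(OC)c3C(=O)[C@@H]2OC)cc1OCc1ccccc1
A6 | alternative 3 | 3-(benzyloxy)-6-{1-[3-(benzyloxy)-4-methoxyphenyl]-2-oxoethoxy}-2,4-dimethoxybenzaldehyde (racemic) | COc1ccc(C(C=O)Oc2cc(OC)c(OCc3ccccc3)c(OC)c2C=O)cc1OCc1ccccc1
A7 | alternative 3 | (2R,3R)-6-(benzyloxy)-2-[3-(benzyloxy)-4-methoxyphenyl]-3-hydroxy-5,7-dimethoxy-2,3-dihydro-4H-chromen-4-one | COc1ccc([C@H]2Oc3cc(OC)c(OCc4ccccc4)c(OC)c3C(=O)[C@@H]2O)cc1OCc1ccccc1
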